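**Plan**
1. Cuts (germacrane numbering: carbocycle C1–C10; lactone C6–O–C12(=O)–C11(=C13)–C7; C14 = methyl on C10; C15 = CH2OH on C4): the C8–O ester and the C3 ketone last, then C7–C8, then C3–C4, then the butenolide (C7=C11, C12–O) and C5–C6.
2. Enabling feature: C8(O)–C7–C11=C13 is a homoallylic alcohol built into the α-methylene-γ-lactone ring, the retron of an SE2' addition of a C13-metalated butenolide (C11=C7) to a C8 aldehyde. This one event closes the ten-membered carbocycle, sets C7 and C8 and unveils the exocyclic methylene.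
3. Forward: butenolide ring first (steps 1–6); the C1–C3/C8–C10 piece from (S)-linalool (steps 7–10; its vinyl group becomes C9–C8, its prenyl end becomes C1=C2–C3); union at C3–C4 (step 11); ten-membered ring (step 17); ester, C3 ketone and C15 hydroxyl last (steps 18–21).
4. Stereochemistry: C6 from catalytic asymmetric alkynylation; C10 from the chiral pool; C7 from C6 in the ring closure; C8 from the chair transition state (8S) followed by Mitsunobu inversion (8R); the ester centre from (R)-2-methylbutanoic acid; 4Z from trans-hydroalumination/iodination; 1E from aldehyde dehydrogenation.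

Key step: step 17

Remark: (S)-(+)-linalool of high enantiomeric purity and 4-methoxybenzyl propargyl ether are taken as purchasable.
Remark: C3 is carried from step 11 to step 20 as a carbinol (both epimers, no descriptor written), because a C3 ketone would lie within five-membered-ring reach of the allylchromium carbon C7; the centre is erased in step 20.

Step 1
Reactants: 1 methyl 2-(hydroxymethyl)prop-2-enoate
Product: 2 methyl 2-{[(tert-butyldimethylsilyl)oxy]methyl}prop-2-enoate
Conditions: TBSCl, imidazole, CH2Cl2, 0 °C to rt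
Reagents that add atoms: tert-butyldimethylsilyl chloride, CC(C)(C)[Si](C)(C)Cl
Why: Imidazole-promoted silylation of a primary alcohol masks the future C13 oxygen so that the acrylate can be attached and ring-closed before the bromide is needed.

Step 2
Reactants: 2 methyl 2-{[(tert-butyldimethylsilyl)oxy]methyl}prop-2-enoate
Product: 3 2-{[(tert-butyldimethylsilyl)oxy]methyl}prop-2-enoic acid
Conditions: LiOH, THF/H2O, 0 °C; then cold aq. HCl to pH 4
Reagents that add atoms: lithium hydroxide, [Li+].[OH-]
Why: Saponification of the methyl ester under mild aqueous hydroxide should leave the primary silyl ether intact and free the acid for esterification.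

Step 3
Reactants: 4 4-methoxybenzyl propargyl ether; 5 (2E)-but-2-enal
Product: 6 (4S,5E)-1-[(4-methoxybenzyl)oxy]hept-5-en-2-yn-4-ol
Conditions: Me2Zn, ProPhenol ligand (cat., antipode that delivers 4S), Ph3PO (cat.), toluene, 0 °C
Reagents that add atoms: none
Why: Catalytic enantioselective alkynylzinc addition to an enal (dinuclear zinc–ProPhenol alkynylation) adds 1,2 and sets the carbinol that becomes C6, the ligand antipode fixing the face of the aldehyde that is attacked.

Step 4
Reactants: 6 (4S,5E)-1-[(4-methoxybenzyl)oxy]hept-5-en-2-yn-4-ol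
Product: 8 (2Z,4S,5E)-2-iodo-1-[(4-methoxybenzyl)oxy]hepta-2,5-dien-4-ol, via cyclic vinylalanate 7 (not isolated)
Conditions: NaAlH2(OCH2CH2OMe)2 (Red-Al), THF, 0 °C; then I2, −78 °C to 0 °C
Reagents that add atoms: iodine, II
Why: Hydroxyl-directed trans-hydroalumination of the propargylic alcohol puts hydride on the proximal and aluminium on the distal alkyne carbon inside a five-membered alanate, and iodinolysis with retention should give the (Z)-iodoalkene (iodine cis to the carbinol carbon) that fixes the C4=C5 geometry, the cold quench outrunning loss of the β-alkoxy group.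

Step 5
Reactants: 8 (2Z,4S,5E)-2-iodo-1-[(4-methoxybenzyl)oxy]hepta-2,5-dien-4-ol; 3 2-{[(tert-butyldimethylsilyl)oxy]methyl}prop-2-enoic acid
Product: 9 (2Z,4S,5E)-2-iodo-1-[(4-methoxybenzyl)oxy]hepta-2,5-dien-4-yl 2-{[(tert-butyldimethylsilyl)oxy]methyl}prop-2-enoate
Conditions: DCC, DMAP (cat.), CH2Cl2, 0 °C to rt
Reagents that add atoms: none
Why: Steglich esterification of the secondary alcohol forms the C12–O bond of the future lactone without touching the C6 centre.

Step 6
Reactants: 9 (2Z,4S,5E)-2-iodo-1-[(4-methoxybenzyl)oxy]hepta-2,5-dien-4-yl 2-{[(tert-butyldimethylsilyl)oxy]methyl}prop-2-enoate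
Product: 10 (5S)-3-{[(tert-butyldimethylsilyl)oxy]methyl}-5-{(1Z)-2-iodo-3-[(4-methoxybenzyl)oxy]prop-1-en-1-yl}furan-2(5H)-one
Conditions: second-generation Grubbs catalyst (cat.), toluene, 80 °C
Reagents that add atoms: none
Why: Ring-closing metathesis between the 2-substituted acrylate and the propenyl group should close the five-membered butenolide (C7=C11) with loss of propene, the trisubstituted iodoalkene being too hindered to enter the catalytic cycle.

Step 7
Reactants: 11 (S)-(+)-linalool
Product: 13 (3S)-3,7-dimethyloct-6-ene-1,3-diol, via organoborane 12 (not isolated)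
Conditions: 9-BBN, THF, 0 °C to rt; then NaOH, H2O2, 0 °C
Reagents that add atoms: hydrogen peroxide, OO
Why: Anti-Markovnikov hydroboration–oxidation with 9-BBN takes the monosubstituted vinyl group and spares the trisubstituted alkene, giving the primary alcohol (future C8 oxygen) while the C10 centre from the chiral pool is untouched.

Step 8
Reactants: 13 (3S)-3,7-dimethyloct-6-ene-1,3-diol
Product: 14 (4S)-2,2,4-trimethyl-4-(4-methylpent-3-en-1-yl)-1,3-dioxane
Conditions: Me2C(OMe)2, PPTS (cat.), CH2Cl2, rt
Reagents that add atoms: 2,2-dimethoxypropane, COC(C)(C)OC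
Why: Acid-catalysed transketalisation ties the 1,3-diol (C8 and C10 oxygens) into a six-membered acetonide with no new stereocentre, which prevents lactol formation after the next step.

Step 9
Reactants: 14 (4S)-2,2,4-trimethyl-4-(4-methylpent-3-en-1-yl)-1,3-dioxane
Product: 16 3-[(4S)-2,2,4-trimethyl-1,3-dioxan-4-yl]propanal, via ozonide 15 (not isolated)
Conditions: O3, CH2Cl2, −78 °C; then PPh3, −78 °C to rt
Reagents that add atoms: ozone, [O-][O+]=O
Why: Ozonolysis of the only alkene with reductive work-up removes the isopropylidene terminus as acetone and leaves the C3 aldehyde.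

Step 10
Reactants: 16 3-[(4S)-2,2,4-trimethyl-1,3-dioxan-4-yl]propanal
Product: 17 (2E)-3-[(4R)-2,2,4-trimethyl-1,3-dioxan-4-yl]prop-2-enal
Conditions: IBX, DMSO/fluorobenzene, 65 °C
Reagents that add atoms: none
Why: IBX-mediated α,β-dehydrogenation of the aldehyde should give the thermodynamic E-enal (C1=C2), further dehydrogenation being blocked by the quaternary γ-carbon C10 (the descriptor changes from 4S to 4R only through CIP priorities).

Step 11
Reactants: 10 (5S)-3-{[(tert-butyldimethylsilyl)oxy]methyl}-5-{(1Z)-2-iodo-3-[(4-methoxybenzyl)oxy]prop-1-en-1-yl}furan-2(5H)-one; 17 (2E)-3-[(4R)-2,2,4-trimethyl-1,3-dioxan-4-yl]prop-2-enal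
Product: 19 C3 allylic alcohol of the joined C1–C15 chain (6R,10R; 4Z,1E; both C3 epimers), via alkenylchromium dichloride 18 (not isolated)
Conditions: CrCl2, NiCl2 (cat.), DMSO, rt; aqueous work-up
Reagents that add atoms: none
Why: The nickel-catalysed, CrCl2-mediated alkenylation of an aldehyde (Nozaki–Hiyama–Kishi coupling) forms C3–C4 with retention of the Z geometry and tolerates the butenolide, silyl ether, acetonide and PMB ether; the C3 carbinol forms without control, which does not matter because C3 is oxidised in step 20.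

Step 12
Reactants: 19 C3 allylic alcohol (both C3 epimers)
Product: 20 C3 tert-butyldimethylsilyl ether of 19
Conditions: TBSOTf, 2,6-lutidine, CH2Cl2, −78 °C
Reagents that add atoms: tert-butyldimethylsilyl trifluoromethanesulfonate, CC(C)(C)[Si](C)(C)OS(=O)(=O)C(F)(F)F
Why: Fast low-temperature silylation of the secondary bis-allylic hydroxyl keeps C3 as a non-electrophilic sp3 carbon for the ring closure and forestalls oxa-Michael addition of the C3 oxygen to the butenolide.

Step 13
Reactants: 20 C3 tert-butyldimethylsilyl ether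
Product: 21 C13 primary allylic alcohol (C3 silyl ether retained)
Conditions: HF·pyridine, pyridine, THF, 0 °C
Reagents that add atoms: none
Why: Buffered fluoride cleaves the unhindered primary allylic silyl ether much faster than the hindered secondary one (steric differentiation of silyl ethers), while the acetonide and PMB ether are stable.

Step 14
Reactants: 21 C13 primary allylic alcohol
Product: 22 C13 allylic bromide (3-(bromomethyl)butenolide)
Conditions: CBr4, PPh3, CH2Cl2, 0 °C
Reagents that add atoms: tetrabromomethane, BrC(Br)(Br)Br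
Why: The Appel reaction converts the primary allylic alcohol into the bromide under neutral conditions that leave the acetonide, silyl ether and lactone untouched.

Step 15
Reactants: 22 C13 allylic bromide
Product: 23 C8,C10 diol (acetonide removed)
Conditions: AcOH/THF/H2O, rt
Reagents that add atoms: none
Why: Mild aqueous acid hydrolyses the strained 1,3-dioxane acetonide faster than it attacks the secondary silyl ether, and the allylic bromide is stable without base.

Step 16
Reactants: 23 C8,C10 diol
Product: 24 C8 aldehyde (bromomethyl-butenolide aldehyde, C10 hydroxyl free)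
Conditions: TEMPO (cat.), PhI(OAc)2, CH2Cl2, rt
Reagents that add atoms: none
Why: Oxoammonium (TEMPO) oxidation is selective for the primary alcohol over the tertiary C10 hydroxyl and does not affect the allylic bromide, giving the β-hydroxy aldehyde needed for ring closure.

Step 17
Reactants: 24 C8 aldehyde
Product: 26 ten-membered α-methylene lactone with 8S hydroxyl (6R,7R,8S,10R; both C3 epimers), via allylchromium dichloride 25 (not isolated)
Conditions: CrCl2 (excess), THF/DMF, rt, slow addition of 24 to a final 0.002 M; aqueous work-up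
Reagents that add atoms: none
Why: Two equivalents of CrCl2 reduce the allylic C13–Br bond of 24 to the allylchromium dichloride 25 (chromium passes from the divalent to the trivalent state), which adds through its γ-carbon C7 to the tethered C8 aldehyde in a closed six-membered chair transition state (SE2' allyl transfer), so that C7–C8 forms while the C11=C13 exocyclic methylene of the lactone is unveiled. The closest known reaction types are the intramolecular Nozaki–Hiyama–Kishi allylation used to close ten-membered germacrane rings and the chromium-mediated addition of 3-(bromomethyl)butenolides to aldehydes. The ten-membered carbocycle closes in a 10-exo-trig mode with respect to the aldehyde carbonyl, and the C7=C11 bond of the butenolide likewise ends up exocyclic to the new ring. C7 is controlled by C6, the aldehyde being delivered to the butenolide face opposite the C5 substituent to give the trans-fused lactone (7R); C8 is controlled by the chair, in which the butenolide ring locks C6 trans to CH2Cr and the C9 chain sits equatorial in the donor solvent, giving the 7,8-anti relationship, that is the 8S alcohol that step 18 inverts. The step needs chemoselectivity for the aldehyde (secured by carrying C3 as a silyl ether and by the inertness of allylchromium towards lactones), γ-regioselectivity (inherent to allylchromium reagents) and ring closure over oligomerisation (secured by slow addition at high dilution and by the two alkenes that restrict the tether).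

Step 18
Reactants: 26 ten-membered lactone with 8S hydroxyl; 27 (2R)-2-methylbutanoic acid
Product: 28 8R (2R)-2-methylbutanoate (C3 silyl ether and C15 PMB ether retained)
Conditions: PPh3, DIAD, toluene, 0 °C to rt
Reagents that add atoms: none
Why: Mitsunobu esterification activates the secondary C8 hydroxyl as an alkoxyphosphonium ion that the carboxylate of 27 displaces by SN2 with inversion (8S to 8R), the tertiary C10 hydroxyl being inert and the α-centre of the acid not being engaged.

Step 19
Reactants: 28 8R ester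
Product: 29 C3 alcohol (both C3 epimers)
Conditions: HF·pyridine, THF, 0 °C to rt
Reagents that add atoms: none
Why: Fluoride-mediated cleavage of the secondary silyl ether is compatible with the ester, the α-methylene lactone and the PMB ether.

Step 20
Reactants: 29 C3 alcohol
Product: 30 C3 ketone (cross-conjugated dienone; C15 PMB ether retained)
Conditions: Dess–Martin periodinane, CH2Cl2, 0 °C to rt
Reagents that add atoms: none
Why: Periodinane oxidation of the bis-allylic secondary alcohol gives the dienone and merges both C3 epimers into one compound, the tertiary C10 hydroxyl being unable to react.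

Step 21
Reactants: 30 C3 ketone
Product: 31 target compound
Conditions: DDQ, CH2Cl2/pH 7 buffer, 0 °C
Reagents that add atoms: none
Why: Oxidative cleavage of the 4-methoxybenzyl ether by DDQ under neutral buffered conditions frees the C15 hydroxyl without affecting the dienone, the α-methylene lactone or the ester.

**Compound list**
1 | methyl 2-(hydroxymethyl)prop-2-enoate | C=C(CO)C(=O)OC | starting material
2 | methyl 2-{[(tert-butyldimethylsilyl)oxy]methyl}prop-2-enoate | C=C(CO[Si](C)(C)C(C)(C)C)C(=O)OC | intermediate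
3 | 2-{[(tert-butyldimethylsilyl)oxy]methyl}prop-2-enoic acid | C=C(CO[Si](C)(C)C(C)(C)C)C(=O)O | intermediate
4 | 1-methoxy-4-[(prop-2-yn-1-yloxy)methyl]benzene (4-methoxybenzyl propargyl ether) | C#CCOCc1ccc(OC)cc1 | starting material
5 | (2E)-but-2-enal | C/C=C/C=O | starting material
6 | (4S,5E)-1-[(4-methoxybenzyl)oxy]hept-5-en-2-yn-4-ol | C/C=C/[C@H](O)C#CCOCc1ccc(OC)cc1 | intermediate
7 | cyclic vinylalanate (sodium salt): five-membered 1,2-oxaaluminol-3-ene from 6, Al(OCH2CH2OMe)2 bound to the carbinol oxygen and to the alkene carbon bearing CH2OPMB | C/C=C/[C@@H]1O[Al-](OCCOC)(OCCOC)C(COCc2ccc(OC)cc2)=C1.[Na+] | intermediate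
8 | (2Z,4S,5E)-2-iodo-1-[(4-methoxybenzyl)oxy]hepta-2,5-dien-4-ol | C/C=C/[C@H](O)/C=C(\I)COCc1ccc(OC)cc1 | intermediate
9 | (2Z,4S,5E)-2-iodo-1-[(4-methoxybenzyl)oxy]hepta-2,5-dien-4-yl 2-{[(tert-butyldimethylsilyl)oxy]methyl}prop-2-enoate | C/C=C/[C@H](OC(=O)C(=C)CO[Si](C)(C)C(C)(C)C)/C=C(\I)COCc1ccc(OC)cc1 | intermediate
10 | (5S)-3-{[(tert-butyldimethylsilyl)oxy]methyl}-5-{(1Z)-2-iodo-3-[(4-methoxybenzyl)oxy]prop-1-en-1-yl}furan-2(5H)-one | O=C1O[C@H](/C=C(\I)COCc2ccc(OC)cc2)C=C1CO[Si](C)(C)C(C)(C)C | intermediate
11 | (S)-(+)-linalool, (3S)-3,7-dimethylocta-1,6-dien-3-ol | C=C[C@@](C)(O)CCC=C(C)C | starting material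
12 | organoborane from 11: 9-borabicyclo[3.3.1]nonan-9-yl group on C1 and 9-BBN borinate on O3 of the (3R)-3,7-dimethyloct-6-ene-1,3-diyl unit | C1CCC2CCCC1B2CC[C@@](C)(OB1C2CCCC1CCC2)CCC=C(C)C | intermediate
13 | (3S)-3,7-dimethyloct-6-ene-1,3-diol | OCC[C@@](C)(O)CCC=C(C)C | intermediate
14 | (4S)-2,2,4-trimethyl-4-(4-methylpent-3-en-1-yl)-1,3-dioxane | CC(C)=CCC[C@]1(C)OC(C)(C)OCC1 | intermediate
15 | ozonide (1,2,4-trioxolane) of 14 | CC1(C)OOC(CC[C@]2(C)OC(C)(C)OCC2)O1 | intermediate
16 | 3-[(4S)-2,2,4-trimethyl-1,3-dioxan-4-yl]propanal | O=CCC[C@]1(C)OC(C)(C)OCC1 | intermediate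
17 | (2E)-3-[(4R)-2,2,4-trimethyl-1,3-dioxan-4-yl]prop-2-enal | O=C/C=C/[C@]1(C)OC(C)(C)OCC1 | intermediate
18 | alkenylchromium dichloride from 10 (CrCl2 group in place of iodine, Z geometry kept) | Cl[Cr](Cl)/C(COCc1ccc(OC)cc1)=C\[C@@H]1C=C(CO[Si](C)(C)C(C)(C)C)C(=O)O1 | intermediate
19 | (5R)-3-{[(tert-butyldimethylsilyl)oxy]methyl}-5-{(1Z,4E)-3-hydroxy-2-{[(4-methoxybenzyl)oxy]methyl}-5-[(4R)-2,2,4-trimethyl-1,3-dioxan-4-yl]penta-1,4-dien-1-yl}furan-2(5H)-one, both epimers at the carbinol (C3); same spatial arrangement at the ring carbon as in 10, the descriptor changes with loss of iodine | O=C1O[C@H](/C=C(COCc2ccc(OC)cc2)\C(O)/C=C/[C@]2(C)OC(C)(C)OCC2)C=C1CO[Si](C)(C)C(C)(C)C | intermediate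
20 | C3 tert-butyldimethylsilyl ether of 19 | O=C1O[C@H](/C=C(COCc2ccc(OC)cc2)\C(O[Si](C)(C)C(C)(C)C)/C=C/[C@]2(C)OC(C)(C)OCC2)C=C1CO[Si](C)(C)C(C)(C)C | intermediate
21 | (5R)-5-{(1Z,4E)-3-[(tert-butyldimethylsilyl)oxy]-2-{[(4-methoxybenzyl)oxy]methyl}-5-[(4R)-2,2,4-trimethyl-1,3-dioxan-4-yl]penta-1,4-dien-1-yl}-3-(hydroxymethyl)furan-2(5H)-one | O=C1O[C@H](/C=C(COCc2ccc(OC)cc2)\C(O[Si](C)(C)C(C)(C)C)/C=C/[C@]2(C)OC(C)(C)OCC2)C=C1CO | intermediate
22 | (5R)-3-(bromomethyl)-5-{(1Z,4E)-3-[(tert-butyldimethylsilyl)oxy]-2-{[(4-methoxybenzyl)oxy]methyl}-5-[(4R)-2,2,4-trimethyl-1,3-dioxan-4-yl]penta-1,4-dien-1-yl}furan-2(5H)-one | O=C1O[C@H](/C=C(COCc2ccc(OC)cc2)\C(O[Si](C)(C)C(C)(C)C)/C=C/[C@]2(C)OC(C)(C)OCC2)C=C1CBr | intermediate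
23 | (5R)-3-(bromomethyl)-5-{(1Z,4E,6R)-3-[(tert-butyldimethylsilyl)oxy]-6,8-dihydroxy-2-{[(4-methoxybenzyl)oxy]methyl}-6-methylocta-1,4-dien-1-yl}furan-2(5H)-one | O=C1O[C@H](/C=C(COCc2ccc(OC)cc2)\C(O[Si](C)(C)C(C)(C)C)/C=C/[C@](C)(O)CCO)C=C1CBr | intermediate
24 | (5R)-3-(bromomethyl)-5-{(1Z,4E,6R)-3-[(tert-butyldimethylsilyl)oxy]-6-hydroxy-2-{[(4-methoxybenzyl)oxy]methyl}-6-methyl-8-oxoocta-1,4-dien-1-yl}furan-2(5H)-one | O=C1O[C@H](/C=C(COCc2ccc(OC)cc2)\C(O[Si](C)(C)C(C)(C)C)/C=C/[C@](C)(O)CC=O)C=C1CBr | intermediate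
25 | allylchromium dichloride from 24 (CrCl2 group on C13 in place of bromine) | O=C1O[C@H](/C=C(COCc2ccc(OC)cc2)\C(O[Si](C)(C)C(C)(C)C)/C=C/[C@](C)(O)CC=O)C=C1C[Cr](Cl)Cl | intermediate
26 | (3aR,4S,6R,7E,10Z,11aR)-9-[(tert-butyldimethylsilyl)oxy]-4,6-dihydroxy-10-{[(4-methoxybenzyl)oxy]methyl}-6-methyl-3-methylidene-3a,4,5,6,9,11a-hexahydrocyclodeca[b]furan-2(3H)-one, both C9 (germacrane C3) epimers | C=C1C(=O)O[C@@H]2/C=C(/COCc3ccc(OC)cc3)C(O[Si](C)(C)C(C)(C)C)/C=C/[C@](C)(O)C[C@H](O)[C@@H]12 | intermediate
27 | (2R)-2-methylbutanoic acid | CC[C@@H](C)C(=O)O | starting material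
28 | (3aR,4R,6R,7E,10Z,11aR)-9-[(tert-butyldimethylsilyl)oxy]-6-hydroxy-10-{[(4-methoxybenzyl)oxy]methyl}-6-methyl-3-methylidene-2-oxo-2,3,3a,4,5,6,9,11a-octahydrocyclodeca[b]furan-4-yl (2R)-2-methylbutanoate, both C9 epimers | C=C1C(=O)O[C@@H]2/C=C(/COCc3ccc(OC)cc3)C(O[Si](C)(C)C(C)(C)C)/C=C/[C@](C)(O)C[C@@H](OC(=O)[C@H](C)CC)[C@@H]12 | intermediate
29 | (3aR,4R,6R,7E,10Z,11aR)-6,9-dihydroxy-10-{[(4-methoxybenzyl)oxy]methyl}-6-methyl-3-methylidene-2-oxo-2,3,3a,4,5,6,9,11a-octahydrocyclodeca[b]furan-4-yl (2R)-2-methylbutanoate, both C9 epimers | C=C1C(=O)O[C@@H]2/C=C(/COCc3ccc(OC)cc3)C(O)/C=C/[C@](C)(O)C[C@@H](OC(=O)[C@H](C)CC)[C@@H]12 | intermediate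
30 | (3aR,4R,6R,7E,10Z,11aR)-6-hydroxy-10-{[(4-methoxybenzyl)oxy]methyl}-6-methyl-3-methylidene-2,9-dioxo-2,3,3a,4,5,6,9,11a-octahydrocyclodeca[b]furan-4-yl (2R)-2-methylbutanoate | C=C1C(=O)O[C@@H]2/C=C(/COCc3ccc(OC)cc3)C(=O)/C=C/[C@](C)(O)C[C@@H](OC(=O)[C@H](C)CC)[C@@H]12 | intermediate
31 | (3aR,4R,6R,7E,10Z,11aR)-6-hydroxy-10-(hydroxymethyl)-6-methyl-3-methylidene-2,9-dioxo-2,3,3a,4,5,6,9,11a-octahydrocyclodeca[b]furan-4-yl (2R)-2-methylbutanoate | C=C1C(=O)O[C@@H]2/C=C(/CO)C(=O)/C=C/[C@](C)(O)C[C@@H](OC(=O)[C@H](C)CC)[C@@H]12 | target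

**Step count**
Total: 21 steps. Longest linear sequence: 15 steps (steps 3–6 or 7–10, then 11–21).

**Steps most likely to fail**

Step 17. What may go wrong: the allylchromium species may be protonated or may couple intermolecularly faster than the ten-membered ring closes, or the ring may close with poor facial control at C8.

Step 18. What may go wrong: elimination towards C9, or displacement with retention at the hindered C8 centre under the redox-condensation conditions. The fallback sets out from 26 and returns at 28; it replaces the Mitsunobu reaction by a two-stage sulfonate inversion. Compound 26 would be sulfonylated selectively at the secondary hydroxyl (ClCH2SO2Cl, pyridine) to the chloromethanesulfonate F1, which the cesium salt of 27 (Cs2CO3, 18-crown-6, toluene, warm) would displace by SN2 with inversion to give 28.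

Step 10. What may go wrong: incomplete dehydrogenation, or acid-promoted loss of the acetonide under the hot oxidising conditions. The fallback sets out from 16 and returns at 17; it replaces the direct dehydrogenation by selenoxide elimination. Organocatalytic α-selenenylation of 16 (N-(phenylseleno)phthalimide, prolinamide catalyst) would give the α-phenylselanyl aldehyde F2, and oxidation (NaIO4) with syn-elimination of the selenoxide would give 17.

**Further compounds**
F1 | step 18 | C8 chloromethanesulfonate of 26 (8S) | C=C1C(=O)O[C@@H]2/C=C(/COCc3ccc(OC)cc3)C(O[Si](C)(C)C(C)(C)C)/C=C/[C@](C)(O)C[C@H](OS(=O)(=O)CCl)[C@@H]12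
F2 | step 10 | 2-(phenylselanyl)-3-[(4R)-2,2,4-trimethyl-1,3-dioxan-4-yl]propanal | O=CC([Se]c1ccccc1)C[C@]1(C)OC(C)(C)OCC1
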